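**Plan**
- Retrosynthesis: the oxocene ring D is cut at C17=C18 (ring-closing metathesis), at the C13–O allyl ether and at C15–C16. The C6 hydroxyl is traced to a C5=C6 olefin, ring A is cut at C3–C4, and rings B and C are cut at C9–C10 and C8–C14, back to an acyclic epoxy-diene made from (2E,6E)-farnesol.
- Forward: the farnesol chain receives an epoxide and a C1–C3 alkynylsilane arm; a cationic bicyclisation closes rings B and C; ring A is closed by an allyl cation–vinylsilane cyclisation; hydroboration follows; the side chain and ring D come last.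
- Enabling feature: in ring A the quaternary C4 carries two identical methyl groups (no stereocentre) and is bonded to ring-fusion C5, whose other neighbour C6 in ring B bears the hydroxyl. C4–C5–C6 can therefore be a 1,1-dimethylallyl cation: its C4 end closes ring A, and the C5=C6 olefin left behind is hydrated later.
- Stereochemistry: the Sharpless epoxide (C5, C10) is the only element set by a catalyst. The chair–chair bicyclisation relays it to C10, C9, C8 and C14 in one event; C13 follows from equatorial O2 capture; C5 and C6 are set together by α-face hydroboration; the ring olefin is Z by ring size.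

Key step: step 11

Remark: carbons are numbered as in the cheilanthane skeleton (ring A C1–C5 and C10; ring B C5–C10; ring C C8, C9, C11–C14; oxocene ring D O and C13–C19), the same numbers are used for the acyclic precursors, and β means the face of the methyl groups on C8 and C10 (α the opposite face).

**Step 1**
Reactants: 1 (2E,6E)-farnesol
Product: 2 (2E,6E)-farnesyl benzyl ether
Conditions: NaH, BnBr, Bu4NI (cat.), THF, 0 °C→rt
Reagents that add atoms: benzyl bromide, BrCc1ccccc1
Why: Williamson ether synthesis on the primary allylic alkoxide should mask the C15 oxygen as an ether that survives the organolithium, Lewis-acid and hydride steps and is removed later in the hydrogenation that also saturates ring A.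

**Step 2**
Reactants: 2 (2E,6E)-farnesyl benzyl ether
Product: 3 (2E,6E,10E)-12-benzyloxy-2,6,10-trimethyldodeca-2,6,10-trien-1-ol
Conditions: SeO2 (cat.), t-BuOOH, salicylic acid (cat.), CH2Cl2, 0 °C→rt
Reagents that add atoms: tert-butyl hydroperoxide, CC(C)(C)OO
Why: Selenium dioxide allylic oxidation (ene reaction followed by a [2,3]-sigmatropic shift) is known to attack the (E)-methyl group of a terminal prenyl unit, so the distal olefin should become the (E)-2-methylallylic alcohol needed for the asymmetric epoxidation, and no stereocentre is formed.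

**Step 3**
Reactants: 3 (2E,6E,10E)-12-benzyloxy-2,6,10-trimethyldodeca-2,6,10-trien-1-ol
Product: 4 (2R,3R)-epoxy alcohol, [(2R,3R)-3-[(3E,7E)-9-benzyloxy-3,7-dimethylnona-3,7-dienyl]-2-methyloxiran-2-yl]methanol
Conditions: Ti(OiPr)4 (cat.), D-(−)-diethyl tartrate (cat.), t-BuOOH, 4 Å MS, CH2Cl2, −20 °C
Reagents that add atoms: tert-butyl hydroperoxide, CC(C)(C)OO
Why: Sharpless asymmetric epoxidation acts only on the allylic alcohol, and D-(−)-diethyl tartrate (the enantiomer of the ligand that gives (2S,3S)-epoxides from (E)-allylic alcohols) should give the (2R,3R)-epoxide, which fixes C5 and C10 as the only stereocentres of the route set by a catalyst.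

**Step 4**
Reactants: 4 (2R,3R)-epoxy alcohol
Product: 6 (2R,3R)-epoxy alkynylsilane (4 with CH2OH replaced by CH2C≡CSiMe3), via epoxy triflate 5 (not isolated)
Conditions: Tf2O, 2,6-lutidine, CH2Cl2, −78 °C; then LiC≡CSiMe3 (from HC≡CSiMe3 and n-BuLi), THF/DMPU, −78 °C
Reagents that add atoms: ethynyltrimethylsilane (as its lithium acetylide), C#C[Si](C)(C)C
Why: Sulfonylation followed by SN2 displacement of the primary triflate by the acetylide, at a temperature where the epoxide is not opened, should install the C1–C3 arm as a silyl-capped propargyl group without touching the two stereocentres.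

**Step 5**
Reactants: 6 (2R,3R)-epoxy alkynylsilane
Product: 7 bicyclic alcohol (rings B and C, trans-fused: 5β-OH, 10β-CH3, 10α-CH2C≡CSiMe3, 9α-H, 8β-CH3, 13-methylene, 14α-H, 14β-CH2OBn)
Conditions: MeAlCl2, CH2Cl2, −78 °C
Reagents that add atoms: none
Why: In this Lewis-acid-initiated epoxy-polyene cyclisation the C8=C9 olefin opens the epoxide at C10 from the side opposite to oxygen and both (E)-olefins add anti through a chair–chair array, which should relay C5/C10 to C9, C8 and C14 in one event (the methyl cis to the chain becomes 10β-axial, the C1 arm equatorial, the ring fusion trans, C15 equatorial), and proton loss from the C13 cation gives the exocyclic olefin (any C12=C13 isomer formed alongside converges in step 6).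

**Step 6**
Reactants: 7 bicyclic alcohol
Product: 9 5β,13α-diol (13β-CH3), via C13 hydroperoxide 8 (not isolated)
Conditions: Mn(dpm)3 (tris(dipivaloylmethanato)manganese, cat.), PhSiH3, O2 (1 atm), i-PrOH/CH2Cl2, 0 °C→rt; then PPh3
Reagents that add atoms: dioxygen, O=O
Why: Mukaiyama hydration (hydrogen-atom transfer from a metal hydride to the CH2 terminus, then capture of the tertiary C13 radical by O2) should be Markovnikov-selective and spare the silylalkyne, and oxygen is expected to approach from the equatorial α side because the axial β side is screened by the syn-axial C8 methyl group, giving the 13α-hydroxy-13β-methyl centre.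

**Step 7**
Reactants: 9 5β,13α-diol
Product: 10 C5 ketone (13α-OH retained)
Conditions: Dess–Martin periodinane, CH2Cl2, rt
Reagents that add atoms: none
Why: Dess–Martin oxidation should convert the secondary C5 alcohol into the ketone while the tertiary C13 alcohol cannot be oxidised and no stereocentre is affected.

**Step 8**
Reactants: 10 C5 ketone
Product: 11 (Z)-vinylsilane ketone (10α-[(Z)-3-(trimethylsilyl)prop-2-enyl])
Conditions: H2 (1 atm), Pd/CaCO3 poisoned with Pb(OAc)2 (Lindlar catalyst), quinoline, EtOAc, rt
Reagents that add atoms: none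
Why: Lindlar semihydrogenation adds H2 syn on the poisoned surface and should stop at the (Z)-vinylsilane, the geometry the ring closure needs, without touching the ketone or the benzyl ether.

**Step 9**
Reactants: 11 (Z)-vinylsilane ketone
Product: 12 2,4,6-triisopropylbenzenesulfonylhydrazone of 11
Conditions: 2,4,6-triisopropylbenzenesulfonyl hydrazide, HCl (cat.), THF, rt
Reagents that add atoms: 2,4,6-triisopropylbenzenesulfonyl hydrazide, NNS(=O)(=O)c1c(C(C)C)cc(C(C)C)cc1C(C)C
Why: Condensation of the ketone with the arenesulfonyl hydrazide gives the hydrazone needed for the Shapiro reaction, a transformation that cyclohexanones with a quaternary α-carbon are known to undergo.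

**Step 10**
Reactants: 12 arenesulfonylhydrazone
Product: 14 tertiary allylic alcohol (C5=C6 olefin, C5 bearing C(CH3)2OH, 13α-OH), via C5 vinyllithium 13 (not isolated)
Conditions: n-BuLi (3.3 equiv), THF, −78→0 °C; then acetone, −78 °C; aq. NH4Cl
Reagents that add atoms: acetone, CC(C)=O
Why: In this Shapiro reaction the base, after removing the N–H and O–H protons, deprotonates C6 (the only α-hydrogens, C10 being quaternary), loss of sulfinate and N2 gives the C5 vinyllithium regiospecifically, and its addition to acetone attaches C4 with both methyl groups and the hydroxyl that serves as the leaving group.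

**Step 11**
Reactants: 14 tertiary allylic alcohol
Product: 16 tricyclic 2,5-diene (ring A closed, 4,4-dimethyl, C2=C3 and C5=C6 olefins), via dimethylallyl cation 15 (not isolated)
Conditions: BF3·OEt2, CH2Cl2, −78 °C; aq. NaHCO3
Reagents that add atoms: none
Why: BF3 assists loss of the tertiary hydroxyl to give the 1,1-dimethylallyl cation spread over C4–C5–C6, C3 of the (Z)-vinylsilane attacks its C4 end, and the β-silyl cation at C2 collapses by loss of the silyl group to leave the C2=C3 olefin (ipso substitution with retention of geometry). The closest known reaction type is the vinylsilane-terminated cation–olefin cyclisation started from an allylic cation. Ring A closes in a 6-endo-trig mode with respect to the vinylsilane (exo with respect to the allyl cation) through a chair-like array in which the C1 arm is equatorial on ring B. No new stereocentre arises, because C4 carries two methyl groups and C5 and C6 stay trigonal; the step instead leaves the C5=C6 olefin through which step 13 sets C5 and C6 together. The selectivity needed is C4 over C6 of the cation and C3 over C2 of the nucleophile: attack at C6 would demand a bridged bicyclo[3.3.1] ring from the equatorial arm, and silicon stabilises positive charge only at C2, so bonding must occur at C3, with the (Z) geometry placing silicon where the new ring bond forms.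

**Step 12**
Reactants: 16 tricyclic 2,5-diene
Product: 17 tricyclic 5-ene-13α,15-diol (ring A saturated, benzyl group removed)
Conditions: H2 (1 atm), Pd/C, EtOH, rt
Reagents that add atoms: none
Why: Heterogeneous hydrogenation should saturate the disubstituted C2=C3 olefin and cleave the benzyl ether by hydrogenolysis in the same operation, while the trisubstituted C5=C6 olefin, flanked by the quaternary C4 and C10, is too hindered to react.

**Step 13**
Reactants: 17 tricyclic 5-ene-13α,15-diol
Product: 19 6α-(pinacolato)boryl-5α-H diol, via C6 alkylborane 18 (not isolated)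
Conditions: BH3·THF (excess), THF, 0→45 °C; then pinacol, rt; aq. NH4Cl
Reagents that add atoms: borane (as BH3·THF), B; pinacol, CC(C)(O)C(C)(C)O
Why: Hydroboration places boron on the less substituted C6 and hydrogen on C5 by syn addition from the α face, the β face being screened by the axial methyl groups on C4, C10 and C8, which sets the trans A/B fusion (5α-H) and the 6α C–B bond in one event, and alcoholysis with pinacol gives a boronic ester that serves as a masked 6α-hydroxyl (boron bound to the two hydroxyls is hydrolysed on work-up).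

**Step 14**
Reactants: 19 6α-boryl diol
Product: 20 C15 iodide (13α-OH and 6α-boronic ester retained)
Conditions: I2, PPh3, imidazole, CH2Cl2, 0 °C→rt
Reagents that add atoms: iodine, II
Why: In this Appel reaction the primary C15 alcohol is converted into the iodide by SN2 displacement of the alkoxyphosphonium ion, whereas the tertiary C13 alcohol and the boronic ester should not react.

**Step 15**
Reactants: 20 C15 iodide
Product: 21 14β-(3-methylbut-3-enyl) compound (13α-OH, 6α-boronic ester)
Conditions: CH2=C(CH3)CH2SnBu3 (3 equiv), AIBN (cat.), benzene, 80 °C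
Reagents that add atoms: tributyl(2-methylallyl)stannane, C=C(C)C[Sn](CCCC)(CCCC)CCCC
Why: In this Keck radical allylation the primary C15 radical formed by iodine abstraction adds to the stannane and β-scission of the tin radical carries the chain, which avoids an SN2 reaction at the hindered C15, tolerates the free tertiary alcohol, and gives the side chain C15–C16–C17(CH3)=CH2.

**Step 16**
Reactants: 21 14β-(3-methylbut-3-enyl) compound
Product: 22 13α-allyl ether
Conditions: KH, allyl bromide, 18-crown-6 (cat.), THF, 0 °C→rt
Reagents that add atoms: allyl bromide, C=CCBr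
Why: Williamson ether synthesis on the potassium alkoxide of the tertiary C13 alcohol with the reactive allylic bromide should give the allyl ether, the C13 hydroxyl being the only free hydroxyl because the C6 oxygen is still masked as the boronic ester.

**Step 17**
Reactants: 22 13α-allyl ether
Product: 23 tetracyclic oxocene 6α-boronic ester
Conditions: second-generation Grubbs catalyst RuCl2(=CHPh)(H2IMes)(PCy3) (cat.), CH2Cl2 (high dilution), 40 °C
Reagents that add atoms: none
Why: Ring-closing metathesis between the allyl ether and the 1,1-disubstituted olefin should close the eight-membered ring, helped by the trans-diequatorial (gauche) arrangement of the two arms on ring C, and the ring size allows only the Z trisubstituted olefin.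

**Step 18**
Reactants: 23 tetracyclic oxocene 6α-boronic ester
Product: 24 CNP0179324.1 (target)
Conditions: H2O2 (30%), NaOH (aq.), THF, 0 °C→rt
Reagents that add atoms: hydrogen peroxide, OO
Why: Oxidation of the alkylboronic ester with basic hydrogen peroxide proceeds by 1,2-migration of C6 from boron to oxygen with retention, which should unveil the equatorial 6α-hydroxyl without touching the allylic ether or the ring olefin.

**Compound list**
1 | (2E,6E)-farnesol, (2E,6E)-3,7,11-trimethyldodeca-2,6,10-trien-1-ol | OC/C=C(C)/CC/C=C(C)/CCC=C(C)C | starting material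
2 | (2E,6E)-farnesyl benzyl ether | CC(C)=CCC/C(C)=C/CC/C(C)=C/COCc1ccccc1 | intermediate
3 | (2E,6E,10E)-12-benzyloxy-2,6,10-trimethyldodeca-2,6,10-trien-1-ol | OC/C(C)=C/CC/C(C)=C/CC/C(C)=C/COCc1ccccc1 | intermediate
4 | [(2R,3R)-3-[(3E,7E)-9-benzyloxy-3,7-dimethylnona-3,7-dienyl]-2-methyloxiran-2-yl]methanol | OC[C@@]1(C)O[C@@H]1CC/C(C)=C/CC/C(C)=C/COCc1ccccc1 | intermediate
5 | trifluoromethanesulfonate of 4 (not isolated) | O=S(=O)(OC[C@@]1(C)O[C@@H]1CC/C(C)=C/CC/C(C)=C/COCc1ccccc1)C(F)(F)F | intermediate
6 | (2R,3R)-epoxide carrying on C10 a methyl and a 3-(trimethylsilyl)prop-2-ynyl group, with the (3E,7E)-9-benzyloxy-3,7-dimethylnona-3,7-dienyl chain on C5 | C[Si](C)(C)C#CC[C@@]1(C)O[C@@H]1CC/C(C)=C/CC/C(C)=C/COCc1ccccc1 | intermediate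
7 | trans-fused bicyclic alcohol (rings B and C): 5β-OH, 10β-CH3, 10α-CH2C≡CSiMe3, 9α-H, 8β-CH3, 13-methylene, 14α-H, 14β-CH2OBn | C=C1CC[C@@H]2[C@@](C)(CC#C[Si](C)(C)C)[C@H](O)CC[C@@]2(C)[C@@H]1COCc1ccccc1 | intermediate
8 | 13α-hydroperoxy-13β-methyl analogue of 9 (not isolated) | C[C@]1(OO)CC[C@@H]2[C@@](C)(CC#C[Si](C)(C)C)[C@H](O)CC[C@@]2(C)[C@@H]1COCc1ccccc1 | intermediate
9 | 5β,13α-diol (13β-CH3, other centres as in 7) | C[C@]1(O)CC[C@@H]2[C@@](C)(CC#C[Si](C)(C)C)[C@H](O)CC[C@@]2(C)[C@@H]1COCc1ccccc1 | intermediate
10 | C5 ketone of 9 (13α-OH) | C[C@]1(O)CC[C@@H]2[C@@](C)(CC#C[Si](C)(C)C)C(=O)CC[C@@]2(C)[C@@H]1COCc1ccccc1 | intermediate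
11 | C5 ketone with 10α-[(Z)-3-(trimethylsilyl)prop-2-enyl] arm | C[C@]1(O)CC[C@@H]2[C@@](C)(C/C=C\[Si](C)(C)C)C(=O)CC[C@@]2(C)[C@@H]1COCc1ccccc1 | intermediate
12 | 2,4,6-triisopropylbenzenesulfonylhydrazone of 11 | C[C@]1(O)CC[C@@H]2[C@@](C)(C/C=C\[Si](C)(C)C)C(=NNS(=O)(=O)c3c(C(C)C)cc(C(C)C)cc3C(C)C)CC[C@@]2(C)[C@@H]1COCc1ccccc1 | intermediate
13 | C5 vinyllithium (C5=C6), lithium C13 alkoxide (not isolated) | C[C@]1(O[Li])CC[C@@H]2[C@@](C)(C/C=C\[Si](C)(C)C)C([Li])=CC[C@@]2(C)[C@@H]1COCc1ccccc1 | intermediate
14 | tertiary allylic alcohol: C5=C6 olefin, C5 bearing C(CH3)2OH, (Z)-vinylsilane arm on C10, 13α-OH | C[C@]1(O)CC[C@@H]2[C@@](C)(C/C=C\[Si](C)(C)C)C(C(C)(C)O)=CC[C@@]2(C)[C@@H]1COCc1ccccc1 | intermediate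
15 | 1,1-dimethylallyl cation C4–C5–C6 derived from 14 (not isolated) | C[C@]1(O)CC[C@@H]2[C@@](C)(C/C=C\[Si](C)(C)C)C([C+](C)C)=CC[C@@]2(C)[C@@H]1COCc1ccccc1 | intermediate
16 | tricyclic 2,5-diene: rings A, B, C; 4,4-dimethyl; 10β-CH3, 9α-H, 8β-CH3, 13α-OH, 13β-CH3, 14α-H, 14β-CH2OBn | C[C@]1(O)CC[C@@H]2[C@@]3(C)CC=CC(C)(C)C3=CC[C@@]2(C)[C@@H]1COCc1ccccc1 | intermediate
17 | tricyclic 5-ene with 13α-OH and 14β-CH2OH | C[C@]1(O)CC[C@@H]2[C@@]3(C)CCCC(C)(C)C3=CC[C@@]2(C)[C@@H]1CO | intermediate
18 | 5α-H, 6α-BH2 adduct with both hydroxyls as O–BH2 (not isolated) | C[C@]1(OB)CC[C@@H]2[C@@]3(C)CCCC(C)(C)[C@@H]3[C@@H](B)C[C@@]2(C)[C@@H]1COB | intermediate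
19 | 5α-H, 6α-(4,4,5,5-tetramethyl-1,3,2-dioxaborolan-2-yl) diol (13α-OH, 14β-CH2OH) | C[C@]1(O)CC[C@@H]2[C@@]3(C)CCCC(C)(C)[C@@H]3[C@@H](B4OC(C)(C)C(C)(C)O4)C[C@@]2(C)[C@@H]1CO | intermediate
20 | 14β-CH2I analogue of 19 | C[C@]1(O)CC[C@@H]2[C@@]3(C)CCCC(C)(C)[C@@H]3[C@@H](B4OC(C)(C)C(C)(C)O4)C[C@@]2(C)[C@@H]1CI | intermediate
21 | 14β-(3-methylbut-3-enyl) compound, 13α-OH, 6α-boronic ester | C[C@]1(O)CC[C@@H]2[C@@]3(C)CCCC(C)(C)[C@@H]3[C@@H](B4OC(C)(C)C(C)(C)O4)C[C@@]2(C)[C@@H]1CCC(C)=C | intermediate
22 | 13α-allyloxy analogue of 21 | C[C@]1(OCC=C)CC[C@@H]2[C@@]3(C)CCCC(C)(C)[C@@H]3[C@@H](B4OC(C)(C)C(C)(C)O4)C[C@@]2(C)[C@@H]1CCC(C)=C | intermediate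
23 | tetracyclic oxocene (Z C17=C18) with 6α-pinacol boronic ester | C/C1=C/CO[C@@]2(C)CC[C@@H]3[C@@]4(C)CCCC(C)(C)[C@@H]4[C@@H](B5OC(C)(C)C(C)(C)O5)C[C@@]3(C)[C@@H]2CC1 | intermediate
24 | CNP0179324.1 | C/C1=C/CO[C@@]2(C)CC[C@@H]3[C@@]4(C)CCCC(C)(C)[C@@H]4[C@@H](O)C[C@@]3(C)[C@@H]2CC1 | target

**Step count and risks**
Total step count: 18. Longest linear sequence: 18 steps (the route is linear from farnesol).

Step 11 (key step). The allyl cation may be lost to other channels before C3 bonds to C4: proton loss to a diene, capture by the C13 hydroxyl or the ether oxygen, or loss of silicon from the vinylsilane by protonolysis. The fallback sets out from ketone 11 and returns at diene 16. Enolisation towards C6 with KN(SiMe3)2 (one further equivalent for the C13 hydroxyl) and trapping with PhNTf2 should give the C5 enol triflate F1. Suzuki–Miyaura coupling with isopropenylboronic acid pinacol ester (Pd(dppf)Cl2, K3PO4, dioxane/water) should give the 2-substituted 1,3-diene F2. A catalytic strong acid with a non-nucleophilic anion (HNTf2, CH2Cl2, −78 °C) should then protonate the terminal CH2 of the diene, so that the same C4–C5–C6 cation forms with no leaving group, no water and no Lewis acid present, and closure by the vinylsilane gives 16.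

Step 5. The cationic cascade may stop after the first ring (proton loss from the C8 cation), or the C10 cation may rearrange before the C8=C9 olefin bonds to it. The fallback sets out from epoxide 6 and returns at 7. A radical cascade with titanocene chloride Cp2TiCl (Cp2TiCl2 cat., Mn powder, Me3SiCl, 2,4,6-collidine, THF) opens the epoxide homolytically to the tertiary C10 radical, two 6-endo closures follow, and the C13 radical is trapped by titanium and loses a β-hydrogen to the exocyclic olefin. The product is expected as the C5 trimethylsilyl ether F3, and dilute HCl in THF should return 7. In this mode C10 is no longer fixed by the epoxide geometry but only by the preference of the larger arm for the equatorial site, so the C10 epimer may have to be separated.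

Step 6. Capture of the planar C13 radical by O2 may show poor facial selectivity, which would scramble the one stereocentre of ring C that no later step can correct. The fallback sets out from 7 (exocyclic isomer) and returns at diol 9. Epoxidation with mCPBA (NaHCO3, CH2Cl2) should occur from the equatorial α side, the axial side being screened by the C8 methyl group, to give the spiro-epoxide F4. LiAlH4 in THF should open it at the CH2 carbon and give 9.

**Further compounds**
F1 | step 11 | C5 enol triflate of ketone 11 (C5=C6) | C[C@]1(O)CC[C@@H]2[C@@](C)(C/C=C\[Si](C)(C)C)C(OS(=O)(=O)C(F)(F)F)=CC[C@@]2(C)[C@@H]1COCc1ccccc1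
F2 | step 11 | 5-isopropenyl 5,6-ene (1,3-diene) with (Z)-vinylsilane arm | C[C@]1(O)CC[C@@H]2[C@@](C)(C/C=C\[Si](C)(C)C)C(C(C)=C)=CC[C@@]2(C)[C@@H]1COCc1ccccc1
F3 | step 5 | C5 trimethylsilyl ether of 7 | C=C1CC[C@@H]2[C@@](C)(CC#C[Si](C)(C)C)[C@H](O[Si](C)(C)C)CC[C@@]2(C)[C@@H]1COCc1ccccc1
F4 | step 6 | 13α-spiro-epoxide of 7 (oxygen α, CH2 β) | O1C[C@@]12CC[C@@H]3[C@@](C)(CC#C[Si](C)(C)C)[C@H](O)CC[C@@]3(C)[C@@H]2COCc1ccccc1
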